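# Proposed synthesis of CNP0398000.1, the (3R)-3-hydroxyphthalide ester, by a photochemical vinylketene–ynol ether benzannulation

Numbering used throughout: ring A is the benzoate ring (C1 carboxyl carbon, C2 OH, C3 Me, C4 OMe, C5 H, C6 Me). Ring B is the benzene ring of the phthalide (lactone C1 carbonyl, O2, C3, ring fusion C3a/C7a, C4 H, C5 OMe, C6 CH2O, C7 OH).

## Structural features

The target is a two-ring ester: the carboxyl group of the pentasubstituted ring A acylates the oxygen of a CH2 group on C6 of ring B. Ring B is fused through C3a/C7a to a five-membered lactone ring, and its C7 hydroxyl lies next to both the lactone carbonyl and the esterified C6 methylene. The only stereocentre is C3 of the lactone ring, a lactol (hemiacylal) carbon with R configuration. No other stereocentre stands near it, so its configuration has to come from a reagent or catalyst, not by relay. This lactol is the most fragile group: it can open reversibly to an achiral formyl acid, which racemises it, most readily once the acid is ionised. The second fragile motif is the ortho-hydroxybenzyl ester, which can expel the ring A carboxylate as an ortho-quinone methide once the C7 phenol is deprotonated. The ring A carbonyl is flanked by the C2 hydroxyl and the C6 methyl, so acylating an alcohol with this acid is slow. The real difficulty lies in combining this hindered ester with a late, site- and face-selective oxidation at C3, and in placing five substituents on each ring without regioisomers. The key step exploits the contiguous C2 hydroxyl, C3 methyl and C4 methoxy of ring A: C2 can come from a ketene carbon, C3 and C4 from the two carbons of an alkoxyalkyne, and C5, C6 and C1 from an enone that already carries the ester to ring B.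

## Logic of the disconnections

**26 ⇒ 25.** The C3–OH bond is cut (C–H oxidation in the forward sense). The lactol is placed last because no later step can then open or epimerise it. The precursor 25 is an achiral, robust phthalide. The forward step must pick one of the two enantiotopic C3 hydrogens (the pro-S one) and leave two aryl methyls, two methoxy groups and the ester methylene alone.

**25 ⇒ 24.** The O–Si bond at C7 is cut. A free C7 phenol would quench the ylide and the amide base and would trap the ketene, so it is masked until ring A exists. The forward desilylation must avoid a free phenoxide, which could eject the ring A carboxylate.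

**24 ⇒ 16 + 19.** The C2–C3, C4–C5 and C1–C2 bonds of ring A are cut. This dissolves ring A into an acyclic diazo enone and a three-carbon ynol ether. It also turns the hindered aryl ester into an ordinary unsaturated ester that is made before the ring exists. The forward step needs a regiospecific ketene–alkyne union, an E enoate, and capture of the ketene by 19 before anything else reacts with it.

**19 ⇒ 17.** Only hydrogen positions change: the triple bond is moved next to oxygen by prototropic isomerisation. The demand is a base strong enough to carry the isomerisation past the allene stage.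

**16 ⇒ 14.** The carbon–nitrogen bond of the diazo group is cut. The diazo group is brought in by transfer onto the methyl ketone, because acylation of a diazoalkane by an unsaturated acid chloride would suffer dipolar cycloaddition to the enoate. The forward step must enolise the methyl ketone in preference to the lactone methylene and the allylic methyl.

**14 ⇒ 10 + 11.** The C2=C3 double bond of the pentenoate is cut (Wittig transform). Diketone 11 is symmetrical, so no regiochemical question arises. The forward step must stop after one olefination and give the E isomer.

**10 ⇒ 7 + 8.** The acyl–oxygen bond at the C6 methylene and the O–Si bond at C7 are cut. This reduces the ring B partner to a simple diol. The forward step must acylate the primary alcohol before the phenol and silylate the phenol without displacing bromide.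

**7 ⇒ 5.** The C6–CH2 bond is cut, removing a one-carbon unit at the formaldehyde oxidation level. The forward step must deliver it ortho (C6) and not para (C4) to the phenol.

**5 ⇒ 4.** The O–CH3 bond at C7 is cut. The forward cleavage must be selective for the methoxy group next to the lactone carbonyl.

**4 ⇒ 2 ⇒ 1.** The C7a–C1 bond and the lactone C–O bond are cut, then the C–Br bond. Compound 1 is symmetrical, so both positions ortho to its CH2OH are equivalent and carboxylation there fixes the phthalide regiochemistry. The forward bromination must avoid the position between the two methoxy groups.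

## Other disconnections considered

**Alternative 1:** The cut runs through ring B itself (C4–C5, C6–C7, C3a–C7a).

- **Forward step:** Triyne A1 joins a propargyl propiolate and a methoxyalkyne carbinol through a diisopropylsilyl group. RhCl(PPh3)3 (monovalent rhodium) would cyclotrimerise it to the oxasilole-fused phthalide A2. Tamao–Fleming oxidation of the aryl–silicon bond would then give diol 7, and steps 5 to 11 would follow unchanged.
- **In favour:** All five ring B substituents are fixed by the tether topology. Neither a selective demethylation nor an ortho-selective hydroxymethylation is needed. On regiocontrol of ring B this is better than steps 3 and 4, which depend on chelation and tethered delivery.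
- **Against:** A1 contains an acid-sensitive ynol ether and an electrophilic silyl propiolate and would need about four steps. The ynol ether may hydrate or oligomerise at the metal. The hindered diisopropylsilyl–aryl bond must be oxidised under basic peroxide next to a lactone.
- **Comparison:** Step economy to 7 is about equal to steps 1 to 4. The mechanism is a metal-mediated (2+2+2) process against a metal-free pericyclic cascade. The alternative does nothing for ring A, the hindered ester or C3, so it could replace the opening of the chosen plan but not its key step.

**Alternative 2:** The cut removes the C6–CH2 and CH2–O(ester) bonds.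

- **Forward step:** Boronate 6, assembled as in step 4, would be heated so that it opens to the ortho-quinone methide A4. The carboxyl group of ring A acid A3 would capture A4 to give A5, which is identical with 25.
- **In favour:** It is highly convergent and needs no protecting group, no diazo compound and no photochemistry. A3 is two steps from a commercial ester. On step economy it is clearly better, about six steps to 25 against ten.
- **Against:** A hindered, weakly nucleophilic carboxylic acid must out-compete oligomerisation of A4 and its return to 6. The phenol oxygen or the electron-rich C5 of A3 may add instead. The product is itself a thermal precursor of A4, so the capture is reversible at the temperature that is needed.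
- **Comparison:** Both plans form the ester at the alkyl carbon and so avoid attack at the crowded carbonyl; on that point they are equal. Both leave the C3 oxidation for the end; equal again. The chosen cascade has closer mechanistic precedent for each bond it forms, while the alternative is shorter but rests on a less established trapping.

**Alternative 3:** The cut removes the C3a–C4 and C7–C7a bonds of ring B.

- **Forward step:** The trioxygenated diene A7 would add to the bromobutenolide A6. Twofold elimination would aromatise the adduct to the acetoxyphthalide A8.
- **In favour:** C3 arrives at the right oxidation level and with R configuration from a small building block, which could be made by lipase acetylation of the racemising hydroxybutenolide. This avoids the late C–H oxidation and is better than the chosen plan on its riskiest step. Regiochemistry follows from diene polarisation and the bromine.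
- **Against:** The acetal hydrogen of A6 and A8 is acidic, so the base needed for aromatisation may epimerise C3. A7 is a hydrolytically labile, fully substituted ketene acetal of several steps. After A8 the silyl ether must be removed, A3 attached (by Mitsunobu alkylation) next to a free phenol and an anomeric acetate, and the acetate cleaved without loss of configuration.
- **Comparison:** The lability of the free lactol at the end is the same in both plans. The step count is about equal. The alternative builds ring B by cycloaddition and forms the hindered ester late, whereas the chosen plan builds ring A and forms that ester early, which is its main advantage here.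

Key step: step 9

Assumption: the C3 lactol of 26 can racemise through its ring-opened formyl acid, so it is generated last, in weakly acidic medium and in the cold, and it is assumed that it keeps its configuration long enough to be isolated under such handling.

## Route

Step 1
Reactants: 1 3,5-dimethoxybenzyl alcohol
Product: 2 2-bromo-3,5-dimethoxybenzyl alcohol
Conditions: N-bromosuccinimide (1.0 equiv), CH2Cl2, 0 °C
Reagents that add atoms: N-bromosuccinimide, O=C1CCC(=O)N1Br
Why: Electrophilic aromatic bromination; the two equivalent positions ortho to CH2OH are each ortho and para to a methoxy group and less hindered than the position between the methoxy groups, so one equivalent should give the 2-bromide.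

Step 2
Reactants: 2 2-bromo-3,5-dimethoxybenzyl alcohol
Product: 4 5,7-dimethoxyphthalide, via hydroxy acid 3 (not isolated)
Conditions: n-BuLi (2.2 equiv), THF, −78 °C; CO2 (gas); then 2 M HCl, 20 °C
Reagents that add atoms: carbon dioxide, O=C=O
Why: Alkoxide formation and bromine–lithium exchange, carboxylation of the aryllithium, and acid-induced lactonisation of 3 onto the neighbouring CH2OH; this is a standard phthalide synthesis from 2-bromobenzyl alcohols.

Step 3
Reactants: 4 5,7-dimethoxyphthalide
Product: 5 7-hydroxy-5-methoxyphthalide
Conditions: BCl3 (1.2 equiv), CH2Cl2, −78 → 0 °C; then H2O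
Reagents that add atoms: none
Why: Chelation-controlled ether cleavage: boron bound between the lactone carbonyl and the adjacent C7 methoxy oxygen activates only that methyl group for chloride attack, and the C5 methoxy group is not engaged.

Step 4
Reactants: 5 7-hydroxy-5-methoxyphthalide
Product: 7 7-hydroxy-6-(hydroxymethyl)-5-methoxyphthalide, via benzodioxaborin 6 (not isolated)
Conditions: PhB(OH)2 (1.2 equiv), (CH2O)n (3 equiv), EtCO2H (0.3 equiv), toluene, reflux, Dean–Stark; then HO(CH2)3OH, THF, 20 °C
Reagents that add atoms: formaldehyde (as paraformaldehyde), C=O
Why: Boronic acid-templated ortho-hydroxymethylation of a phenol: the aryloxyboron tether delivers formaldehyde only to the free ortho carbon C6 (C7a is substituted, the para carbon C4 is out of reach) and closes to 6. Transesterification with the diol then releases 7.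

Step 5
Reactants: 7 7-hydroxy-6-(hydroxymethyl)-5-methoxyphthalide; 8 bromoacetyl bromide
Product: 10 [7-(tert-butyldimethylsilyloxy)-5-methoxyphthalid-6-yl]methyl bromoacetate, via phenol bromoacetate 9 (not isolated)
Conditions: 8 (1.05 equiv), 2,6-lutidine (3 equiv), CH2Cl2, −40 °C; then t-BuMe2SiOTf (1.3 equiv), −40 → 0 °C
Reagents that add atoms: tert-butyldimethylsilyl triflate, CC(C)(C)[Si](C)(C)OS(=O)(=O)C(F)(F)F
Why: O-acylation then O-silylation; the primary benzylic alcohol should react with the acyl bromide well before the doubly flanked phenol that is hydrogen-bonded to the lactone carbonyl, and the silyl triflate then caps that phenol. The hindered base cannot displace the bromide, and immediate silylation removes the phenol that could eject the ester.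

Step 6
Reactants: 10 [7-(tert-butyldimethylsilyloxy)-5-methoxyphthalid-6-yl]methyl bromoacetate; 11 2,3-butanedione
Product: 14 [7-(tert-butyldimethylsilyloxy)-5-methoxyphthalid-6-yl]methyl (E)-3-methyl-4-oxopent-2-enoate, via phosphonium bromide 12 (not isolated), via phosphorus ylide 13 (not isolated)
Conditions: PPh3 (1.0 equiv), CH2Cl2, 20 °C; then Et3N (1.1 equiv), 11 (3 equiv), 0 → 20 °C
Reagents that add atoms: none
Why: Quaternisation, deprotonation to the ester-stabilised ylide and Wittig olefination of one carbonyl of the activated diketone; stabilised ylides give the thermodynamically preferred E enoate (acetyl trans to the ester). Excess 11 and the lower electrophilicity of the product enone should prevent a second olefination.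

Step 7
Reactants: 14 [7-(tert-butyldimethylsilyloxy)-5-methoxyphthalid-6-yl]methyl (E)-3-methyl-4-oxopent-2-enoate
Product: 16 [7-(tert-butyldimethylsilyloxy)-5-methoxyphthalid-6-yl]methyl (E)-5-diazo-3-methyl-4-oxopent-2-enoate, via trifluoroacetyl diketone 15 (not isolated)
Conditions: LiN(SiMe3)2 (1.1 equiv), THF, −78 °C; CF3CO2CH2CF3 (1.2 equiv), −78 °C; then 4-AcNHC6H4SO2N3 (1.5 equiv), Et3N (1.5 equiv), H2O (1 equiv), MeCN, 20 °C; work-up at pH 7
Reagents that add atoms: 4-acetamidobenzenesulfonyl azide, CC(=O)Nc1ccc(cc1)S(=O)(=O)N=[N+]=[N-]
Why: Detrifluoroacetylative diazo transfer: kinetic enolisation of the methyl ketone and Claisen trifluoroacetylation give 15, whose activated methylene accepts the diazo group (Regitz-type transfer) with loss of the trifluoroacetyl group. No diazoalkane or acid chloride is used that could add to the enoate.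

Step 8
Reactants: 17 methyl propargyl ether
Product: 19 1-methoxypropyne, via methoxyallene 18 (not isolated)
Conditions: NaNH2 (1.2 equiv), liquid NH3, −33 °C; NH4Cl; distillation, kept as a solution in ClCH2CH2Cl
Reagents that add atoms: none
Why: Base-mediated prototropic isomerisation (propargyl to allenyl to 1-alkynyl ether); the amide base in ammonia carries the rearrangement past allene 18 by deprotonation and reprotonation at the terminal carbon.

Step 9
Reactants: 16 [7-(tert-butyldimethylsilyloxy)-5-methoxyphthalid-6-yl]methyl (E)-5-diazo-3-methyl-4-oxopent-2-enoate; 19 1-methoxypropyne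
Product: 24 [7-(tert-butyldimethylsilyloxy)-5-methoxyphthalid-6-yl]methyl 2-hydroxy-4-methoxy-3,6-dimethylbenzoate, via vinylketene 20 (not isolated), via vinylcyclobutenone 21 (not isolated), via dienylketene 22 (not isolated), via cyclohexadienone 23 (not isolated)
Conditions: 19 (3 equiv), ClCH2CH2Cl (0.1 M), hν (365 nm LED, Pyrex), 20 °C; then 80 °C
Reagents that add atoms: none
Why: Irradiation expels N2 from 16 and the alkenyl group migrates (Wolff rearrangement) to give vinylketene 20; the nucleophilic, methyl-bearing carbon of 19 attacks the ketene carbonyl carbon and the (2+2) cycloaddition closes the four-membered ring of 21, with the methoxy carbon bonded to the former diazo carbon. Warming opens 21 by four-electron electrocyclic cleavage of its C(=O)–C(sp3) bond; this opening is reversible and drains through isomer 22, in which ketene and alkenyl group are cis. Ring A is closed by a thermal disrotatory six-electron electrocyclisation of 22 (ketene carbon onto the ester-bearing alkene terminus, six-membered carbocycle), and tautomerisation of dienone 23 to the phenol makes the sequence irreversible. The closest known reaction type is the Danheiser benzannulation in its photochemical Wolff form with alkoxyalkynes. No stereocentre is created, since the sp3 carbons of 21 and 23 end as aromatic carbons. The regiochemistry (OH at C2, Me at C3, OMe at C4) rests on the polarisation of the ynol ether in the ketene cycloaddition. The E enoate keeps the ester on the outside of the closing triene and away from the ketene, and the C7 silyl ether and the excess of 19 keep the ketene from being captured by a phenol.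

Step 10
Reactants: 24 [7-(tert-butyldimethylsilyloxy)-5-methoxyphthalid-6-yl]methyl 2-hydroxy-4-methoxy-3,6-dimethylbenzoate
Product: 25 (7-hydroxy-5-methoxyphthalid-6-yl)methyl 2-hydroxy-4-methoxy-3,6-dimethylbenzoate
Conditions: HF·pyridine, pyridine, THF, 0 °C
Reagents that add atoms: none
Why: Fluoride cleavage of an aryl silyl ether under buffered, weakly acidic conditions; no free phenoxide builds up, so loss of the ring A carboxylate through an ortho-quinone methide is avoided, and the hindered ester and the lactone are not attacked.

Step 11
Reactants: 25 (7-hydroxy-5-methoxyphthalid-6-yl)methyl 2-hydroxy-4-methoxy-3,6-dimethylbenzoate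
Product: 26 [(3R)-3,7-dihydroxy-5-methoxyphthalid-6-yl]methyl 2-hydroxy-4-methoxy-3,6-dimethylbenzoate
Conditions: unspecific peroxygenase from Agrocybe aegerita (recombinant evolved variant), H2O2 (1.2 equiv, syringe pump), citric acid/Na3C6H5O7 buffer pH 4.5, MeCN (20% v/v), 10 °C; extraction into cold EtOAc
Reagents that add atoms: hydrogen peroxide, OO
Why: Proposed new method: a heme-thiolate peroxygenase is proposed to abstract the 3-pro-S hydrogen of 25 with its oxoferryl porphyrin radical cation and to return hydroxyl to the same face (oxygen rebound), which sets C3 as R. The C3–H bonds are the only ones that are both benzylic and next to oxygen and so should be the weakest toward hydrogen abstraction, but site and face selectivity must come from the binding pocket and require screening of a panel of peroxygenases and P450 variants. The closest known reaction types are peroxygenase- and P450-catalysed benzylic hydroxylation of alkylbenzenes, O-dealkylation by hydroxylation of a C–H next to oxygen, and metabolic P450 hydroxylation of 3-alkylphthalides at C3.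

## Compound list

1 | 3,5-dimethoxybenzyl alcohol | COc1cc(CO)cc(OC)c1 | starting material
2 | 2-bromo-3,5-dimethoxybenzyl alcohol | COc1cc(CO)c(Br)c(OC)c1 | intermediate
3 | 2-(hydroxymethyl)-4,6-dimethoxybenzoic acid | COc1cc(CO)c(C(=O)O)c(OC)c1 | intermediate
4 | 5,7-dimethoxyphthalide (5,7-dimethoxyisobenzofuran-1(3H)-one) | COc1cc2COC(=O)c2c(OC)c1 | intermediate
5 | 7-hydroxy-5-methoxyphthalide | COc1cc(O)c2C(=O)OCc2c1 | intermediate
6 | cyclic phenylboronate of 7 (2-phenyl-4H-1,3,2-dioxaborin ring fused across O7 and the C6 methylene of 5-methoxyphthalide) | COc1cc2COC(=O)c2c2OB(OCc12)c1ccccc1 | intermediate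
7 | 7-hydroxy-6-(hydroxymethyl)-5-methoxyphthalide | COc1cc2COC(=O)c2c(O)c1CO | intermediate
8 | bromoacetyl bromide | O=C(Br)CBr | starting material
9 | (7-hydroxy-5-methoxyphthalid-6-yl)methyl bromoacetate | COc1cc2COC(=O)c2c(O)c1COC(=O)CBr | intermediate
10 | [7-(tert-butyldimethylsilyloxy)-5-methoxyphthalid-6-yl]methyl bromoacetate | COc1cc2COC(=O)c2c(O[Si](C)(C)C(C)(C)C)c1COC(=O)CBr | intermediate
11 | 2,3-butanedione | CC(=O)C(C)=O | starting material
12 | triphenylphosphonium bromide from 10 ({2-oxo-2-[(7-silyloxy-5-methoxyphthalid-6-yl)methoxy]ethyl}triphenylphosphonium bromide) | COc1cc2COC(=O)c2c(O[Si](C)(C)C(C)(C)C)c1COC(=O)C[P+](c1ccccc1)(c1ccccc1)c1ccccc1.[Br-] | intermediate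
13 | ylide of 12 ([7-silyloxy-5-methoxyphthalid-6-yl]methyl (triphenylphosphoranylidene)acetate) | COc1cc2COC(=O)c2c(O[Si](C)(C)C(C)(C)C)c1COC(=O)C=P(c1ccccc1)(c1ccccc1)c1ccccc1 | intermediate
14 | [7-(tert-butyldimethylsilyloxy)-5-methoxyphthalid-6-yl]methyl (E)-3-methyl-4-oxopent-2-enoate | CC(=O)/C(C)=C/C(=O)OCc1c(OC)cc2COC(=O)c2c1O[Si](C)(C)C(C)(C)C | intermediate
15 | [7-(tert-butyldimethylsilyloxy)-5-methoxyphthalid-6-yl]methyl (E)-7,7,7-trifluoro-3-methyl-4,6-dioxohept-2-enoate | O=C(CC(=O)/C(C)=C/C(=O)OCc1c(OC)cc2COC(=O)c2c1O[Si](C)(C)C(C)(C)C)C(F)(F)F | intermediate
16 | [7-(tert-butyldimethylsilyloxy)-5-methoxyphthalid-6-yl]methyl (E)-5-diazo-3-methyl-4-oxopent-2-enoate | [N-]=[N+]=CC(=O)/C(C)=C/C(=O)OCc1c(OC)cc2COC(=O)c2c1O[Si](C)(C)C(C)(C)C | intermediate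
17 | methyl propargyl ether (3-methoxyprop-1-yne) | COCC#C | starting material
18 | methoxyallene (1-methoxypropa-1,2-diene) | COC=C=C | intermediate
19 | 1-methoxypropyne | COC#CC | intermediate
20 | [7-(tert-butyldimethylsilyloxy)-5-methoxyphthalid-6-yl]methyl (2E)-3-methyl-5-oxopenta-2,4-dienoate (vinylketene) | O=C=C/C(C)=C/C(=O)OCc1c(OC)cc2COC(=O)c2c1O[Si](C)(C)C(C)(C)C | intermediate
21 | [7-(tert-butyldimethylsilyloxy)-5-methoxyphthalid-6-yl]methyl (E)-3-(2-methoxy-3-methyl-4-oxocyclobut-2-en-1-yl)but-2-enoate (racemic at the ring sp3 carbon) | COC1=C(C)C(=O)C1/C(C)=C/C(=O)OCc1c(OC)cc2COC(=O)c2c1O[Si](C)(C)C(C)(C)C | intermediate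
22 | [7-(tert-butyldimethylsilyloxy)-5-methoxyphthalid-6-yl]methyl (2E,4E)-5-methoxy-3,6-dimethyl-7-oxohepta-2,4,6-trienoate (dienylketene, ketene and alkenyl group cis) | O=C=C(C)/C(OC)=C\C(C)=C\C(=O)OCc1c(OC)cc2COC(=O)c2c1O[Si](C)(C)C(C)(C)C | intermediate
23 | [7-(tert-butyldimethylsilyloxy)-5-methoxyphthalid-6-yl]methyl 4-methoxy-3,6-dimethyl-2-oxocyclohexa-3,5-diene-1-carboxylate (racemic) | COC1=C(C)C(=O)C(C(=O)OCc2c(OC)cc3COC(=O)c3c2O[Si](C)(C)C(C)(C)C)C(C)=C1 | intermediate
24 | [7-(tert-butyldimethylsilyloxy)-5-methoxyphthalid-6-yl]methyl 2-hydroxy-4-methoxy-3,6-dimethylbenzoate | COc1cc(C)c(C(=O)OCc2c(OC)cc3COC(=O)c3c2O[Si](C)(C)C(C)(C)C)c(O)c1C | intermediate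
25 | (7-hydroxy-5-methoxyphthalid-6-yl)methyl 2-hydroxy-4-methoxy-3,6-dimethylbenzoate | COc1cc(C)c(C(=O)OCc2c(OC)cc3c(c2O)C(=O)OC3)c(O)c1C | intermediate
26 | [(3R)-3,7-dihydroxy-5-methoxyphthalid-6-yl]methyl 2-hydroxy-4-methoxy-3,6-dimethylbenzoate | COc1cc(C)c(C(=O)OCc2c(OC)cc3c(c2O)C(=O)O[C@H]3O)c(O)c1C | target

## Step count and least certain steps

Total: 11 steps. Longest linear sequence: 10 steps (steps 1 to 7, then 9, 10 and 11); step 8 is a one-step side branch.

**Step 11 (enzymatic hydroxylation).**
- **What may go wrong:** hydroxylation at other sites (the aryl methyl groups, O-demethylation through a methoxy C–H, the ester methylene); one-electron oxidation of the phenols by the peroxidase activity; poor discrimination between the two C3 hydrogens; loss of configuration by ring–chain equilibration in the aqueous buffer.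
- **Fallback, from 24 back to 26:** Double deprotonation of 24 with LiN(iPr)2 (2.2 equiv, THF, −78 °C; phenoxide first, then the lactone-stabilised benzylic anion at C3) and hydroxylation with a camphorsulfonyl oxaziridine (enolate hydroxylation with an N-sulfonyloxaziridine), followed by acidification to pH 3, should give the racemic silylated lactol F1. Buffered HF·pyridine as in step 10 would give the racemic target F2. Preparative chromatography on a chiral stationary phase (cold, acidified eluent) would deliver 26. The unwanted (S)-enantiomer F3 would be left to re-equilibrate through its open formyl acid form and recycled.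

**Step 9 (key step).**
- **What may go wrong:** photoisomerisation of the enoate to the Z form, after which the ketene is captured by the ester carbonyl or the ring closure stalls; acylation of the newly formed phenol by unreacted vinylketene; incomplete thermal conversion of the cyclobutenone; oligomerisation of the ynol ether.
- **Fallback, from 7 back to 25:** Ring A is not built but bought. Commercial methyl 2,4-dihydroxy-3,6-dimethylbenzoate F4 would be methylated at the non-chelated C4 hydroxyl (MeI, K2CO3, acetone) to methyl 2-hydroxy-4-methoxy-3,6-dimethylbenzoate F5 and hydrolysed (KOH, aqueous DMSO, 90 °C) to 2-hydroxy-4-methoxy-3,6-dimethylbenzoic acid F6. Mitsunobu coupling of F6 with the primary alcohol of 7 (PPh3, diisopropyl azodicarboxylate, THF, 0 °C) forms the ester by alkylation of the carboxylate, so the crowded carbonyl is never attacked, and should give 25 directly.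

**Step 7 (diazo transfer).**
- **What may go wrong:** competing deprotonation at the lactone methylene or at the allylic methyl; conjugate addition to the oxo-enoate with self-condensation; partial loss of the aryl silyl ether under the aqueous amine conditions.
- **Fallback, from 14 back to 16:** Soft enolisation of 14 (Me3SiOTf, Et3N, CH2Cl2, 0 °C) should give the silyl dienol ether F7. Bromination with N-bromosuccinimide (THF, −78 °C) would give the bromomethyl ketone F8. Treatment with N,N'-ditosylhydrazine and DBU (THF, 0 °C) would convert the bromide into the diazo ketone 16 without any strong amide base.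

**Step 4 (ortho-hydroxymethylation).**
- **What may go wrong:** slow or incomplete conversion, because the phenol is tied up in a hydrogen bond to the lactone carbonyl and the ring is deactivated; oligomerisation of the boronate on prolonged heating.
- **Fallback, from 5 back to 7:** Magnesium-mediated ortho-formylation (MgCl2, Et3N, paraformaldehyde, MeCN, reflux) should give 6-formyl-7-hydroxy-5-methoxyphthalide F9. Reduction of the aldehyde with NaBH4 (THF/MeOH, 0 °C), which leaves the lactone intact, would give 7.

**Step 5 (selective acylation and silylation in one flask).**
- **What may go wrong:** acylation of the phenol in competition with the alcohol; loss of bromoacetate from the ortho-hydroxybenzyl ester before the phenol is silylated.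
- **Fallback, from 7 back to 10:** Both hydroxyls would be silylated (t-BuMe2SiCl, imidazole, DMF) to the bis-silyl ether F10. The primary alkyl silyl ether would be cleaved selectively under mild acid (pyridinium p-toluenesulfonate, MeOH, 20 °C) to the silylated carbinol F11. Acylation of F11 with 8 (pyridine, CH2Cl2, −20 °C) would give 10.

## Further compounds

F1 | step 11 | racemic [7-(tert-butyldimethylsilyloxy)-3-hydroxy-5-methoxyphthalid-6-yl]methyl 2-hydroxy-4-methoxy-3,6-dimethylbenzoate | COc1cc(C)c(C(=O)OCc2c(OC)cc3C(O)OC(=O)c3c2O[Si](C)(C)C(C)(C)C)c(O)c1C
F2 | step 11 | racemic (3,7-dihydroxy-5-methoxyphthalid-6-yl)methyl 2-hydroxy-4-methoxy-3,6-dimethylbenzoate | COc1cc(C)c(C(=O)OCc2c(OC)cc3c(c2O)C(=O)OC3O)c(O)c1C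
F3 | step 11 | [(3S)-3,7-dihydroxy-5-methoxyphthalid-6-yl]methyl 2-hydroxy-4-methoxy-3,6-dimethylbenzoate | COc1cc(C)c(C(=O)OCc2c(OC)cc3c(c2O)C(=O)O[C@@H]3O)c(O)c1C
F4 | step 9 | methyl 2,4-dihydroxy-3,6-dimethylbenzoate | COC(=O)c1c(C)cc(O)c(C)c1O
F5 | step 9 | methyl 2-hydroxy-4-methoxy-3,6-dimethylbenzoate | COC(=O)c1c(C)cc(OC)c(C)c1O
F6 | step 9 | 2-hydroxy-4-methoxy-3,6-dimethylbenzoic acid | COc1cc(C)c(C(=O)O)c(O)c1C
F7 | step 7 | [7-(tert-butyldimethylsilyloxy)-5-methoxyphthalid-6-yl]methyl (E)-3-methyl-4-(trimethylsilyloxy)penta-2,4-dienoate | C=C(O[Si](C)(C)C)/C(C)=C/C(=O)OCc1c(OC)cc2COC(=O)c2c1O[Si](C)(C)C(C)(C)C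
F8 | step 7 | [7-(tert-butyldimethylsilyloxy)-5-methoxyphthalid-6-yl]methyl (E)-5-bromo-3-methyl-4-oxopent-2-enoate | BrCC(=O)/C(C)=C/C(=O)OCc1c(OC)cc2COC(=O)c2c1O[Si](C)(C)C(C)(C)C
F9 | step 4 | 6-formyl-7-hydroxy-5-methoxyphthalide | COc1cc2COC(=O)c2c(O)c1C=O
F10 | step 5 | 7-(tert-butyldimethylsilyloxy)-6-[(tert-butyldimethylsilyloxy)methyl]-5-methoxyphthalide | COc1cc2COC(=O)c2c(O[Si](C)(C)C(C)(C)C)c1CO[Si](C)(C)C(C)(C)C
F11 | step 5 | 7-(tert-butyldimethylsilyloxy)-6-(hydroxymethyl)-5-methoxyphthalide | COc1cc2COC(=O)c2c(O[Si](C)(C)C(C)(C)C)c1CO
A1 | alternative 1 | prop-2-yn-1-yl 3-{[(3-methoxyprop-2-yn-1-yl)oxy]di(propan-2-yl)silyl}prop-2-ynoate | C#CCOC(=O)C#C[Si](C(C)C)(C(C)C)OCC#COC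
A2 | alternative 1 | oxasilole-fused 5-methoxyphthalide (diisopropylsilyl bridge from C7 through oxygen to the C6 methylene) | COc1cc2COC(=O)c2c2c1CO[Si]2(C(C)C)C(C)C
A3 | alternative 2 | 2-hydroxy-4-methoxy-3,6-dimethylbenzoic acid | COc1cc(C)c(C(=O)O)c(O)c1C
A4 | alternative 2 | 5-methoxy-6-methylideneisobenzofuran-1,7(3H,6H)-dione (ortho-quinone methide) | COC1=CC2=C(C(=O)OC2)C(=O)C1=C
A5 | alternative 2 | (7-hydroxy-5-methoxyphthalid-6-yl)methyl 2-hydroxy-4-methoxy-3,6-dimethylbenzoate (identical with 25) | COc1cc(C)c(C(=O)OCc2c(OC)cc3c(c2O)C(=O)OC3)c(O)c1C
A6 | alternative 3 | (R)-5-acetoxy-3-bromofuran-2(5H)-one | CC(=O)O[C@@H]1OC(=O)C(Br)=C1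
A7 | alternative 3 | 2-[(tert-butyldimethylsilyloxy)methyl]-1,3-dimethoxy-1-(trimethylsilyloxy)buta-1,3-diene | C=C(OC)C(CO[Si](C)(C)C(C)(C)C)=C(OC)O[Si](C)(C)C
A8 | alternative 3 | (R)-3-acetoxy-6-[(tert-butyldimethylsilyloxy)methyl]-7-hydroxy-5-methoxyphthalide | COc1cc2c(c(O)c1CO[Si](C)(C)C(C)(C)C)C(=O)O[C@H]2OC(C)=O
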